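**Plan**

- Retrosynthesis: remove eight O‑methyl groups; cut the upper dihydrobenzofuran (on ring A) at its C2–C3 bond (rhodium carbene C–H insertion); cut the lower dihydrobenzofuran (on ring B) at O–C6(aryl) and C5–CH(Ar) together; cut the seven‑membered ring at C5–C5a (Friedel–Crafts acylation); cut the C11–ring A bond (Negishi coupling of an enol triflate).
- Forward: deoxybenzoin → enol triflate → Negishi coupling with a ring A iodide → carboxy‑directed asymmetric hydrogenation → dibenzosuberone → dibenzosuberane → (3+2) annulation with 4‑methoxybenzaldehyde → ring A bromide to ketone → carbene insertion → epimerization → demethylation.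
- Numbering used below: dibenzo[a,d][7]annulene core; ring A = C1–C4 with C4a/C11a; ring B = C6–C9 with C5a/C9a; C5 = carbon between the rings; C11 = CH(aryl).
- Enabling feature: in the dibenzosuberane the C5 methylene lies between C4a of ring A and C5a of ring B (doubly benzylic, the most acidic C–H), and ring B carries fluorine on C6, ortho to C5a, the carbon that bears the furan oxygen in the target; C5 is the nucleophile and C6 the electrophile toward the aldehyde C=O.
- Stereochemistry: C11 from the iridium‑catalysed hydrogenation; C5 from C11 (attack anti to the pseudoaxial aryl group); the adjacent O–CH centre from C5 (trans); upper ring C3 from the chiral dirhodium catalyst; upper ring C2 by acid equilibration to trans.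

Key step: step 9

Assumption: the enantiomers of the chiral iridium catalyst (step 6) and of the chiral dirhodium catalyst (step 14) are taken to be the ones that deliver 13 and 30, respectively.

**Route**

Step 1
Reactants: 1 2-(3-fluoro-5-methoxyphenyl)acetic acid; 2 1,3-dimethoxybenzene
Product: 4 1-(2,4-dimethoxyphenyl)-2-(3-fluoro-5-methoxyphenyl)ethan-1-one, via mixed anhydride 3 (not isolated)
Conditions: (CF3CO)2O (2 equiv), H3PO4 (cat), CH2Cl2, 0 to 25 °C
Reagents that add atoms: none
Why: Friedel–Crafts acylation through the mixed trifluoroacetic anhydride, in which 1,3-dimethoxybenzene is far more nucleophilic than the fluoroanisole ring of 1 and reacts at C4 (para to one methoxy group and ortho to the other), so the deoxybenzoin should form without a new stereocentre.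

Step 2
Reactants: 4 1-(2,4-dimethoxyphenyl)-2-(3-fluoro-5-methoxyphenyl)ethan-1-one
Product: 6 (Z)-1-(2,4-dimethoxyphenyl)-2-(3-fluoro-5-methoxyphenyl)ethenyl trifluoromethanesulfonate, via potassium enolate 5 (not isolated)
Conditions: KN(SiMe3)2, THF, −78 °C; then PhNTf2, −78 to 0 °C
Reagents that add atoms: N-phenylbis(trifluoromethanesulfonimide), O=S(=O)(N(c1ccccc1)S(=O)(=O)C(F)(F)F)C(F)(F)F
Why: Enol triflate formation, in which the aryl benzyl ketone gives the conjugated (Z)-enolate (oxygen cis to the 3-fluoro-5-methoxyphenyl group) and O-sulfonylation keeps that geometry.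

Step 3
Reactants: 7 methyl 4-bromo-3,5-dimethoxybenzoate
Product: 8 methyl 4-bromo-2-iodo-3,5-dimethoxybenzoate
Conditions: NIS (1.05 equiv), CF3CO2H (cat), MeCN, 25 °C
Reagents that add atoms: N-iodosuccinimide, O=C1CCC(=O)N1I
Why: Electrophilic aromatic iodination, in which the two free positions of 7 are equivalent and each is ortho and para to a methoxy group, so one equivalent of reagent should give a single mono-iodide.

Step 4
Reactants: 8 methyl 4-bromo-2-iodo-3,5-dimethoxybenzoate; 6 (Z)-1-(2,4-dimethoxyphenyl)-2-(3-fluoro-5-methoxyphenyl)ethenyl trifluoromethanesulfonate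
Product: 11 methyl 4-bromo-2-[(Z)-1-(2,4-dimethoxyphenyl)-2-(3-fluoro-5-methoxyphenyl)ethenyl]-3,5-dimethoxybenzoate, via arylmagnesium chloride 9 (not isolated), via arylzinc chloride 10 (not isolated)
Conditions: i-PrMgCl·LiCl, THF, −40 °C; ZnCl2, −40 to 25 °C; then 6, Pd(OAc)2 (3 mol%), SPhos (6 mol%), THF, 50 °C
Reagents that add atoms: none
Why: Iodine–magnesium exchange is selective for the C–I bond ortho to the ester over the hindered electron-rich C–Br bond, and transmetalation to zinc followed by Negishi coupling on zerovalent palladium joins the aryl group to the enol triflate carbon with retention of the alkene geometry.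

Step 5
Reactants: 11 methyl 4-bromo-2-[(Z)-1-(2,4-dimethoxyphenyl)-2-(3-fluoro-5-methoxyphenyl)ethenyl]-3,5-dimethoxybenzoate
Product: 12 4-bromo-2-[(Z)-1-(2,4-dimethoxyphenyl)-2-(3-fluoro-5-methoxyphenyl)ethenyl]-3,5-dimethoxybenzoic acid
Conditions: LiOH, THF/MeOH/H2O, 60 °C; then aq HCl
Reagents that add atoms: lithium hydroxide, [Li+].[OH-]
Why: Saponification of a methyl ester with only one ortho substituent frees the carboxyl group that directs the next step, and no stereocentre is involved.

Step 6
Reactants: 12 4-bromo-2-[(Z)-1-(2,4-dimethoxyphenyl)-2-(3-fluoro-5-methoxyphenyl)ethenyl]-3,5-dimethoxybenzoic acid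
Product: 13 4-bromo-2-[(1S)-1-(2,4-dimethoxyphenyl)-2-(3-fluoro-5-methoxyphenyl)ethyl]-3,5-dimethoxybenzoic acid
Conditions: H2 (10 atm), [Ir(cod)(SIPHOX)]B[3,5-(CF3)2C6H3]4 (2 mol%; the like diastereomer of the ligand, its enantiomer chosen for the configuration of 13), Cs2CO3 (0.5 equiv), MeOH, 45 °C
Reagents that add atoms: none
Why: Carboxy-directed asymmetric hydrogenation, in which the carboxylate binds monovalent iridium and delivers H2 to one face of the neighbouring triaryl alkene, the chiral spiro phosphine-oxazoline ligand setting the new benzylic centre as (S) from the single (Z)-alkene while the aryl bromide and fluoride are left alone by this homogeneous catalyst.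

Step 7
Reactants: 13 4-bromo-2-[(1S)-1-(2,4-dimethoxyphenyl)-2-(3-fluoro-5-methoxyphenyl)ethyl]-3,5-dimethoxybenzoic acid
Product: 15 (11S)-2-bromo-11-(2,4-dimethoxyphenyl)-6-fluoro-1,3,8-trimethoxy-10,11-dihydro-5H-dibenzo[a,d][7]annulen-5-one, via mixed anhydride 14 (not isolated)
Conditions: (CF3CO)2O, CH2Cl2, 0 °C; then CF3SO3H (10 mol%), 0 to 25 °C
Reagents that add atoms: none
Why: Intramolecular Friedel–Crafts acylation closes the seven-membered ring at the ring B carbon that is para to the methoxy group and ortho to fluorine (the usual orientation of 3-fluoroanisoles), whereas a six-ring closure onto the dimethoxyphenyl group would have to occur meta to both of its methoxy groups, and C11 is not touched.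

Step 8
Reactants: 15 (11S)-2-bromo-11-(2,4-dimethoxyphenyl)-6-fluoro-1,3,8-trimethoxy-10,11-dihydro-5H-dibenzo[a,d][7]annulen-5-one
Product: 16 (11S)-2-bromo-11-(2,4-dimethoxyphenyl)-6-fluoro-1,3,8-trimethoxy-10,11-dihydro-5H-dibenzo[a,d][7]annulene
Conditions: Et3SiH (3 equiv), CF3CO2H, CH2Cl2, 0 to 25 °C
Reagents that add atoms: none
Why: Ionic hydrogenation, in which the protonated diaryl ketone is reduced to the carbinol and ionized to a cation stabilized by the para methoxy group of ring B that the silane reduces to the C5 methylene, with C–Br, C–F and C11 inert.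

Step 9
Reactants: 16 (11S)-2-bromo-11-(2,4-dimethoxyphenyl)-6-fluoro-1,3,8-trimethoxy-10,11-dihydro-5H-dibenzo[a,d][7]annulene; 17 4-methoxybenzaldehyde
Product: 20 bromo trans-dihydrobenzofuran: 16 in which C5 and C6 are bridged by CH(4-methoxyphenyl)–O (CH on C5; O on C6 in place of F); 5S; bridge carbon S; 11S, via diarylmethyllithium 18 (not isolated), via lithium alkoxide 19 (not isolated)
Conditions: LiTMP (lithium 2,2,6,6-tetramethylpiperidide, 1.2 equiv), THF, −78 °C; 17 (1.3 equiv), −78 °C; then KOt-Bu (1.0 equiv), 18-crown-6, −78 to 50 °C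
Reagents that add atoms: none
Why: Proposed new method: LiTMP removes a proton from C5, the only CH2 flanked by two arenes (ring A and ring B), the diarylmethyl anion 18 adds to aldehyde 17 to give alkoxide 19, and after lithium-to-potassium exchange the alkoxide displaces the C6 fluoride by intramolecular SNAr, so the C–C bond and the aryl C–O bond form in one flask. The closest known reaction types are the benzylic lithiation and aldehyde addition of diarylmethanes, the alkoxide SNAr cyclization of 2-(2-fluorophenyl)ethanols to dihydrobenzofurans, and the one-pot deprotonation, addition and SNAr of 2-fluorotoluenes with nitriles that gives indoles; the combination on a diarylmethane with an aldehyde is the untested part. The furan ring closes by 5-exo-trig attack of the alkoxide oxygen on C6 (addition–elimination), which is possible because C6 is ortho to C5a and is slightly activated by the meta methoxy group at C8. C5 is set by C11: the 2,4-dimethoxyphenyl group should sit pseudoaxial on the seven-membered ring (away from the C1 methoxy group) and shield one face of the planar carbanion, so the aldehyde should add anti to it (5,11-trans), while the O–CH centre is set relative to C5 in the reversible addition and irreversible ring closure, the 2,3-trans diaryl arrangement being the less crowded and any cis isomer being convertible by acid as in step 15. The step needs deprotonation at C5 rather than at C11–H or at C7–H between fluorine and methoxy, and no attack on C–Br, which the higher acidity of the doubly benzylic CH2, the bulk of the amide base (which cannot exchange bromine) and the low temperature should secure, and it needs ring closure to outrun base-induced opening of the product, which is why only one equivalent of KOt-Bu is used.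

Step 10
Reactants: 20 bromo trans-dihydrobenzofuran; 21 N,3,5-trimethoxy-N-methylbenzamide
Product: 24 ketone: 20 with 3,5-dimethoxybenzoyl at C2 in place of Br, via aryllithium 22 (not isolated), via lithium hemiaminal 23 (not isolated)
Conditions: n-BuLi (1.05 equiv), THF, −78 °C; then 21, −78 to 0 °C; aq NH4Cl
Reagents that add atoms: none
Why: Bromine–lithium exchange at −78 °C is faster than any deprotonation, and the di-ortho-methoxy aryllithium adds once to the amide (Weinreb ketone synthesis) because the chelated adduct 23 collapses to the hindered ketone only on work-up.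

Step 11
Reactants: 24 ketone with 3,5-dimethoxybenzoyl at C2
Product: 25 phenol: 24 with OH at C1 in place of OMe
Conditions: BCl3 (1.2 equiv), CH2Cl2, −78 to 0 °C; then H2O
Reagents that add atoms: none
Why: Chelation-controlled demethylation, in which BCl3 bound to the ketone cleaves a methyl ether ortho to it, and of the two candidates the C1 methoxy group (wedged between the ketone-bearing C2 and C11a and twisted out of the ring plane) is the more basic and should go first, the six other methoxy groups having no ortho carbonyl.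

Step 12
Reactants: 25 phenol with OH at C1; 26 4-methoxybenzyl chloride
Product: 27 ether: 25 with O–CH2(4-methoxyphenyl) at C1
Conditions: K2CO3, NaI (cat), DMF, 60 °C
Reagents that add atoms: none
Why: Williamson ether synthesis on the phenoxide installs the 4-methoxybenzyl group whose CH2 becomes C2 of the upper dihydrofuran.

Step 13
Reactants: 27 ether with O–CH2(4-methoxyphenyl) at C1
Product: 28 hydrazone of ketone 27 (C=N–NH2; E/Z not defined)
Conditions: N2H4·H2O (excess), AcOH (cat), n-BuOH, 110 °C
Reagents that add atoms: hydrazine hydrate, NN.O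
Why: Hydrazone formation by condensation, for which the di-ortho-substituted benzophenone needs excess hydrazine, acid catalysis and heat, and nothing else in 27 reacts with hydrazine.

Step 14
Reactants: 28 hydrazone of ketone 27
Product: 30 octa-O-methyl target with cis upper dihydrofuran (upper ring 2R,3S; other centres as in the target), via diazo compound 29 (not isolated)
Conditions: MnO2 (8 equiv), Rh2(PTAD)4 (1 mol%; the enantiomer that delivers 3S in the upper ring), CH2Cl2, 0 to 25 °C
Reagents that add atoms: none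
Why: MnO2 oxidizes the hydrazone to the diaryldiazomethane 29, which the divalent rhodium carboxylate turns into a donor/donor carbene that inserts into the adjacent benzylic O–CH2 bond (intramolecular 1,5 C–H insertion), the chiral ligands fixing C3 of the new ring as (S) and the concerted insertion giving the 2,3-cis ring, while the C–H bonds of the neighbouring methoxy group are far less reactive.

Step 15
Reactants: 30 octa-O-methyl target with cis upper dihydrofuran
Product: 31 octa-O-methyl ether of the target (both dihydrofurans trans; all five centres S)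
Conditions: CF3CO2H (5 equiv), CH2Cl2, 0 °C
Reagents that add atoms: none
Why: Acid-mediated epimerization, in which reversible ionization of the O–C2 bond to a 4-methoxybenzyl cation and re-closure moves the 4-methoxyphenyl group to the more stable 2,3-trans position while C3 from step 14 is untouched, and any cis lower ring left from step 9 converges in the same way.

Step 16
Reactants: 31 octa-O-methyl ether of the target
Product: 32 CNP0154774.1 (target)
Conditions: BBr3 (20 equiv), CH2Cl2, −78 to 25 °C; then MeOH/H2O
Reagents that add atoms: none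
Why: Global O-demethylation of eight aryl methyl ethers with BBr3, in which no stereocentre bears a group that the reagent removes and the trans dihydrofurans are the thermodynamic isomers should their benzylic C–O bonds ionize reversibly.

**Compound list**

1 | 2-(3-fluoro-5-methoxyphenyl)acetic acid | COc1cc(F)cc(CC(=O)O)c1 | starting material
2 | 1,3-dimethoxybenzene | COc1cccc(OC)c1 | starting material
3 | mixed anhydride of 1 with trifluoroacetic acid | COc1cc(F)cc(CC(=O)OC(=O)C(F)(F)F)c1 | intermediate
4 | 1-(2,4-dimethoxyphenyl)-2-(3-fluoro-5-methoxyphenyl)ethan-1-one | COc1cc(F)cc(CC(=O)c2ccc(OC)cc2OC)c1 | intermediate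
5 | potassium (Z)-enolate of 4 | COc1cc(F)cc(/C=C(\[O-])c2ccc(OC)cc2OC)c1.[K+] | intermediate
6 | (Z)-1-(2,4-dimethoxyphenyl)-2-(3-fluoro-5-methoxyphenyl)ethenyl trifluoromethanesulfonate | COc1cc(F)cc(/C=C(\OS(=O)(=O)C(F)(F)F)c2ccc(OC)cc2OC)c1 | intermediate
7 | methyl 4-bromo-3,5-dimethoxybenzoate | COC(=O)c1cc(OC)c(Br)c(OC)c1 | starting material
8 | methyl 4-bromo-2-iodo-3,5-dimethoxybenzoate | COC(=O)c1cc(OC)c(Br)c(OC)c1I | intermediate
9 | [3-bromo-2,4-dimethoxy-6-(methoxycarbonyl)phenyl]magnesium chloride | COC(=O)c1cc(OC)c(Br)c(OC)c1[Mg]Cl | intermediate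
10 | [3-bromo-2,4-dimethoxy-6-(methoxycarbonyl)phenyl]zinc chloride | COC(=O)c1cc(OC)c(Br)c(OC)c1[Zn]Cl | intermediate
11 | methyl 4-bromo-2-[(Z)-1-(2,4-dimethoxyphenyl)-2-(3-fluoro-5-methoxyphenyl)ethenyl]-3,5-dimethoxybenzoate | COC(=O)c1cc(OC)c(Br)c(OC)c1/C(=C\c1cc(F)cc(OC)c1)c1ccc(OC)cc1OC | intermediate
12 | 4-bromo-2-[(Z)-1-(2,4-dimethoxyphenyl)-2-(3-fluoro-5-methoxyphenyl)ethenyl]-3,5-dimethoxybenzoic acid | OC(=O)c1cc(OC)c(Br)c(OC)c1/C(=C\c1cc(F)cc(OC)c1)c1ccc(OC)cc1OC | intermediate
13 | 4-bromo-2-[(1S)-1-(2,4-dimethoxyphenyl)-2-(3-fluoro-5-methoxyphenyl)ethyl]-3,5-dimethoxybenzoic acid | OC(=O)c1cc(OC)c(Br)c(OC)c1[C@@H](Cc1cc(F)cc(OC)c1)c1ccc(OC)cc1OC | intermediate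
14 | mixed anhydride of 13 with trifluoroacetic acid | O=C(OC(=O)C(F)(F)F)c1cc(OC)c(Br)c(OC)c1[C@@H](Cc1cc(F)cc(OC)c1)c1ccc(OC)cc1OC | intermediate
15 | (11S)-2-bromo-11-(2,4-dimethoxyphenyl)-6-fluoro-1,3,8-trimethoxy-10,11-dihydro-5H-dibenzo[a,d][7]annulen-5-one | COc1cc2C(=O)c3c(F)cc(OC)cc3C[C@@H](c3ccc(OC)cc3OC)c2c(OC)c1Br | intermediate
16 | (11S)-2-bromo-11-(2,4-dimethoxyphenyl)-6-fluoro-1,3,8-trimethoxy-10,11-dihydro-5H-dibenzo[a,d][7]annulene | COc1cc2Cc3c(F)cc(OC)cc3C[C@@H](c3ccc(OC)cc3OC)c2c(OC)c1Br | intermediate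
17 | 4-methoxybenzaldehyde | COc1ccc(C=O)cc1 | starting material
18 | C5-lithio derivative of 16 (diarylmethyllithium) | COc1cc2[CH-]c3c(F)cc(OC)cc3C[C@@H](c3ccc(OC)cc3OC)c2c(OC)c1Br.[Li+] | intermediate
19 | lithium alkoxide from addition of 18 to 17 (C5–CH(O−)(4-methoxyphenyl)) | COc1cc2[C@H]([C@H]([O-])c3ccc(OC)cc3)c3c(F)cc(OC)cc3C[C@@H](c3ccc(OC)cc3OC)c2c(OC)c1Br.[Li+] | intermediate
20 | bromo trans-dihydrobenzofuran: 16 with C5 and C6 bridged by CH(4-methoxyphenyl)–O (CH on C5; O on C6); 5S; bridge carbon S; 11S | COc1cc2[C@H]3c4c(O[C@@H]3c3ccc(OC)cc3)cc(OC)cc4C[C@@H](c3ccc(OC)cc3OC)c2c(OC)c1Br | intermediate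
21 | N,3,5-trimethoxy-N-methylbenzamide | CON(C)C(=O)c1cc(OC)cc(OC)c1 | starting material
22 | aryllithium: 20 with Li at C2 in place of Br | COc1cc2[C@H]3c4c(O[C@@H]3c3ccc(OC)cc3)cc(OC)cc4C[C@@H](c3ccc(OC)cc3OC)c2c(OC)c1[Li] | intermediate
23 | lithium hemiaminal adduct of 22 and 21 | COc1cc2[C@H]3c4c(O[C@@H]3c3ccc(OC)cc3)cc(OC)cc4C[C@@H](c3ccc(OC)cc3OC)c2c(OC)c1C(O[Li])(N(C)OC)c1cc(OC)cc(OC)c1 | intermediate
24 | ketone: 20 with 3,5-dimethoxybenzoyl at C2 in place of Br | COc1cc2[C@H]3c4c(O[C@@H]3c3ccc(OC)cc3)cc(OC)cc4C[C@@H](c3ccc(OC)cc3OC)c2c(OC)c1C(=O)c1cc(OC)cc(OC)c1 | intermediate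
25 | phenol: 24 with OH at C1 | COc1cc2[C@H]3c4c(O[C@@H]3c3ccc(OC)cc3)cc(OC)cc4C[C@@H](c3ccc(OC)cc3OC)c2c(O)c1C(=O)c1cc(OC)cc(OC)c1 | intermediate
26 | 4-methoxybenzyl chloride | COc1ccc(CCl)cc1 | starting material
27 | ether: 25 with O–CH2(4-methoxyphenyl) at C1 | COc1cc2[C@H]3c4c(O[C@@H]3c3ccc(OC)cc3)cc(OC)cc4C[C@@H](c3ccc(OC)cc3OC)c2c(OCc2ccc(OC)cc2)c1C(=O)c1cc(OC)cc(OC)c1 | intermediate
28 | hydrazone of ketone 27 | COc1cc2[C@H]3c4c(O[C@@H]3c3ccc(OC)cc3)cc(OC)cc4C[C@@H](c3ccc(OC)cc3OC)c2c(OCc2ccc(OC)cc2)c1C(=NN)c1cc(OC)cc(OC)c1 | intermediate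
29 | diazo compound from 28 | COc1cc2[C@H]3c4c(O[C@@H]3c3ccc(OC)cc3)cc(OC)cc4C[C@@H](c3ccc(OC)cc3OC)c2c(OCc2ccc(OC)cc2)c1C(=[N+]=[N-])c1cc(OC)cc(OC)c1 | intermediate
30 | octa-O-methyl target with cis upper dihydrofuran (upper ring 2R,3S) | COc1ccc([C@@H]2Oc3c4c(cc(OC)c3[C@@H]2c2cc(OC)cc(OC)c2)[C@H]2c3c(cc(OC)cc3O[C@@H]2c2ccc(OC)cc2)C[C@H]4c2ccc(OC)cc2OC)cc1 | intermediate
31 | octa-O-methyl ether of the target (all five centres S) | COc1ccc([C@H]2Oc3c4c(cc(OC)c3[C@@H]2c2cc(OC)cc(OC)c2)[C@H]2c3c(cc(OC)cc3O[C@@H]2c2ccc(OC)cc2)C[C@H]4c2ccc(OC)cc2OC)cc1 | intermediate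
32 | CNP0154774.1 | Oc1ccc([C@H]2Oc3c4c(cc(O)c3[C@@H]2c2cc(O)cc(O)c2)[C@H]2c3c(cc(O)cc3O[C@@H]2c2ccc(O)cc2)C[C@H]4c2ccc(O)cc2O)cc1 | target

**Summary**

Total steps: 16. Longest linear sequence: 15 steps (steps 1, 2 and 4 to 16).

Steps most likely to fail:

1. Step 9 (proposed new method). Metalation may occur on ring B next to fluorine and lead to fluoride loss, the alkoxide may revert to its components before ring closure, or the base may open the newly formed dihydrofuran by elimination. The fallback uses known reaction types, sets out from 15 and comes back at 20. The C6 fluoride of 15, activated by the ortho ketone, is displaced by sodium 4-methoxybenzyl alkoxide (4-methoxybenzyl alcohol, NaH, DMF) to give the 6-(4-methoxybenzyloxy) ketone F1. Condensation with hydrazine (AcOH, n-BuOH, heat) gives the hydrazone F2. MnO2 with Rh2(PTAD)4 (enantiomer matched to C11) gives the diazo compound F3, whose carbene inserts into the O–CH2 bond to give the cis-fused dihydrobenzofuran F4. Trifluoroacetic acid then epimerizes the O–CH centre to the trans isomer 20.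

2. Step 6. Hydrogen delivery to the hindered triaryl alkene may be slow or poorly face-selective. The fallback sets out from 12 and comes back at 13. Directed hydrogenation with the achiral complex [Ir(cod)(PCy3)(py)]PF6 gives the racemic acid F5. Crystallization with 1-phenylethylamine (whichever enantiomer gives the less soluble salt of the S acid) gives the diastereomerically pure salt F6. Acidification returns 13.

3. Step 11. The reagent may cleave the C3 methyl ether instead of the C1 one, or both. The fallback sets out from 24 and comes back at 25. Excess BCl3 cleaves both methyl ethers ortho to the ketone to give the bis-phenol F7. One equivalent of MeI with K2CO3 in acetone then methylates the less hindered C3 hydroxyl, leaving the C1 hydroxyl (flanked by C11a and the ketone) free, which is 25.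

Further compounds
F1 | step 9 | (11S)-2-bromo-11-(2,4-dimethoxyphenyl)-1,3,8-trimethoxy-6-[(4-methoxyphenyl)methoxy]-10,11-dihydro-5H-dibenzo[a,d][7]annulen-5-one | COc1cc2C(=O)c3c(OCc4ccc(OC)cc4)cc(OC)cc3C[C@@H](c3ccc(OC)cc3OC)c2c(OC)c1Br
F2 | step 9 | hydrazone of F1 | COc1cc2C(=NN)c3c(OCc4ccc(OC)cc4)cc(OC)cc3C[C@@H](c3ccc(OC)cc3OC)c2c(OC)c1Br
F3 | step 9 | 5-diazo compound from F2 | COc1cc2C(=[N+]=[N-])c3c(OCc4ccc(OC)cc4)cc(OC)cc3C[C@@H](c3ccc(OC)cc3OC)c2c(OC)c1Br
F4 | step 9 | cis-dihydrobenzofuran epimer of 20 (O–CH centre R) | COc1cc2[C@H]3c4c(O[C@H]3c3ccc(OC)cc3)cc(OC)cc4C[C@@H](c3ccc(OC)cc3OC)c2c(OC)c1Br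
F5 | step 6 | racemic 4-bromo-2-[1-(2,4-dimethoxyphenyl)-2-(3-fluoro-5-methoxyphenyl)ethyl]-3,5-dimethoxybenzoic acid | OC(=O)c1cc(OC)c(Br)c(OC)c1C(Cc1cc(F)cc(OC)c1)c1ccc(OC)cc1OC
F6 | step 6 | 1-phenylethylammonium salt of acid 13 (single diastereomer; amine stereochemistry not shown) | CC([NH3+])c1ccccc1.[O-]C(=O)c1cc(OC)c(Br)c(OC)c1[C@@H](Cc1cc(F)cc(OC)c1)c1ccc(OC)cc1OC
F7 | step 11 | bis-phenol: 24 with OH at C1 and C3 | Oc1cc2[C@H]3c4c(O[C@@H]3c3ccc(OC)cc3)cc(OC)cc4C[C@@H](c3ccc(OC)cc3OC)c2c(O)c1C(=O)c1cc(OC)cc(OC)c1
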